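At 25 h, the time at which I had to read the single product, the earlier runs were over: their last readings stood at 20.0 h, so I needed a way across the gap.

| setting | north-east | west | south | Saturday's | Monday's | Friday's | Thursday's |
|---|---|---|---|---|---|---|---|
| substrate | 0.14 M | 0.14 M | 0.14 M | 0.14 M | 0.14 M | 0.14 M | 0.14 M |
| coupling partner | 0.069 M | 0.11 M | 0.18 M | 0.0600 M | 0.0800 M | 0.120 M | 0.200 M |
| scavenger | 0.070 M (fed, over 1.0 h) | 0.070 M (fed, over 1.0 h) | 0.070 M (fed, over 1.0 h) | 0.0700 M (fed, over 1.0 h) | 0.0700 M (fed, over 1.0 h) | 0.0700 M (fed, over 1.0 h) | 0.0700 M (fed, over 1.0 h) |
| remark | run made earlier; the fed solution adds 0.50 times the starting volume | run made earlier; the fed solution adds 0.50 times the starting volume | run made earlier; the fed solution adds 0.50 times the starting volume | the fed solution adds 0.50 times the starting volume | the fed solution adds 0.50 times the starting volume | the fed solution adds 0.50 times the starting volume | the fed solution adds 0.50 times the starting volume |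
| time |  |  |  | 25 h | 25 h | 25 h | 25 h |

| run | time / h | single product / % |
|---|---|---|
| north-east | 1.50 | 18.0 |
| north-east | 4.00 | 17.8 |
| north-east | 8.00 | 16.5 |
| north-east | 12.0 | 15.3 |
| north-east | 20.0 | 12.5 |
| west | 1.33 | 17.9 |
| west | 2.50 | 18.7 |
| west | 5.00 | 17.4 |
| west | 10.0 | 15.5 |
| west | 20.0 | 14.5 |
| south | 4.00 | 12.3 |
| south | 8.00 | 12.2 |
| south | 10.0 | 11.4 |
| south | 15.0 | 11.4 |
| south | 20.0 | 10.9 |

(readings scatter by 0.5 percentage points)

- in percentages every species weighs as the substrate in it: one side product counts as two
- for released group the idle adduct is counted in
- charges are per starting volume, the dose included; the dosed solution carries all of it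
- what was read earlier has a scatter of 0.5 percentage points, one standard deviation
- what may be going on: substrate + coupling partner -> single product + released group; coupling partner + single product -> double product + released group; coupling partner + released group <-> idle adduct; scavenger + released group -> scavenged by-product; substrate + single product -> side product
- "hardly changes" means that all values lie within two and a half points (for a concentration: within two and a half percent of the largest)

- [single product] at the end for Saturday's, Monday's, Friday's, Thursday's, in this order
- the course of these numbers from the first flask to the last (falls, then rises / falls all the way / hardly changes / rises all the way / rises, then falls)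

I solved the two ends of the row first and joined them afterwards. In the north-east run, the fall per hour of the logarithm of the single-product reading, from the first reading to the last, came to 0.0197 h⁻¹; this is my tail constant, which treats the tail as a pseudo-first-order loss. Carried from the last reading to 25 h, it gave 11.3% of the substrate charged. The feed raises the volume by half, so the substrate charged corresponds to 0.0933 M at the end, and my estimate for the north-east run was 0.0106 M.

The south run was the weak link, because its fall from first to last reading was 1.4 percentage points against a scatter of 0.5 points on each reading. So I reforged it from means, the first two readings against the last two. That gave a tail constant of 0.00818 h⁻¹, smaller than the north-east one, and an end of 10.5%, or 0.00979 M.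

To join the ends I used the west run, whose tail constant of 0.0113 h⁻¹ gave 13.7%, or 0.0128 M. That estimate stands above both ends, by at least 2.4 points, against a scatter of 0.5 points on a single reading. Since the four flasks spread around these charges, I committed to a hump.

The forecast went on to the four flasks themselves, with 0.0093 M, 0.0117 M, 0.0121 M and 0.009 M, so rises, then falls: “The peak rises with partner at low charge, since more single product forms.”

The simulation gave 0.0106 M, 0.0119 M, 0.0125 M and 0.00849 M, so rises, then falls, and the forecast held.

    substrate + coupling partner → single product + released group (k = 13.5 M⁻¹ h⁻¹)
    coupling partner + single product → double product + released group (k = 41.3 M⁻¹ h⁻¹)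
    coupling partner + released group ⇌ idle adduct, settled at all times (K = 2.20 M⁻¹)
    scavenger + released group → scavenged by-product (k = 106 M⁻¹ h⁻¹)
    substrate + single product → side product (k = 0.294 M⁻¹ h⁻¹)

Part of the tail is the side-product step: with that step taken away, Saturday's ends at 0.0166 M instead of 0.0106 M. Spread over the hours after the feed, this loss is 0.0186 h⁻¹, beside the tail constant of 0.0197 h⁻¹ from the north-east run. In Thursday's, the turning of substrate + single product into side product separates 0.0100 M from 0.00849 M, which is 0.00685 h⁻¹, beside the 0.00818 h⁻¹ read from the south run. Thursday's value also belongs to the moment of reading: ten times later, its single product stands at 0.00287 M.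

The readings are simulated for an exercise; noise was put on by code.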